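## Analysis of the target

The target is a 2,3,4,5-tetrasubstituted oxolane lignan. Ring atom O1 is flanked by C2 and C5, each carrying a 4-hydroxy-3-methoxyphenyl group; C3 carries a methyl and a tertiary hydroxyl group, and C4 carries a methyl group. All four ring carbons are stereocentres, (2R,3S,4S,5R): the two aryl groups are cis, the C3 methyl lies on their face, and the C3 hydroxyl and the C4 methyl lie together on the opposite face. The sensitive points are the two benzylic ring bonds C2–O1 and C5–O1 (ionised by acid to quinone-methide-like cations, and open to hydrogenolysis), the tertiary alcohol (dehydration) and the electron-rich free phenols. The hard part is the fully substituted carbinol C3, wedged between benzylic C2 and C4, whose oxygen must point away from the neighbouring aryl group; in addition a single enantiomer is required of a molecule whose two halves differ only at C3. The strategy rests on two features. C2–O1–C5 with two identical aryl groups is the skeleton of a symmetrical carbonyl ylide, so no regiochemistry arises. C3–C4 is a former double bond whose C3 end already carries the oxygen; if the C3 methyl is read as a reduced carboxyl carbon, that alkene is a captodative 2-oxybut-2-enoate, and the ring with all four stereocentres follows from one cycloaddition.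

## Retrosynthetic reasoning

**17 from 16.** The two phenols are masked as benzyl ethers, which withstand base, hydride and the photo-oxidative key step and are removed without acid. Only the two aryl O–CH2 bonds are cut in the last step.

**16 from 14 and 13, through 15.** The C3 methyl is traced back to a hydroxymethyl group: the exocyclic C–O bond is cut, not a ring bond. This lets C3 carry a carboxyl carbon earlier, the acceptor a dipolarophile needs. The tertiary C3–O bond is never broken, so the C3 configuration is safe. Forward, the primary hydroxyl of 13 is sulfonylated to 14, and a hydride donor closes and then opens spiro-oxirane 15 at its CH2 group.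

**13 from 12.** The 1,2-diol is the reduced form of a lactone whose second oxygen is tied to the C3 oxygen through one acetal carbon. One hydride reduction makes the CH2OH group, frees the C3 hydroxyl and removes the stereocontrolling group.

**12 from 10 and 11; 11 from 6.** C2–C3 and C4–C5 are cut together. These are the only two C–C bonds joining the symmetrical C2–O1–C5 unit to the C3–C4 unit, and cutting them gives a 1,3-dipole and an alkene, with all four stereocentres and the ring traced to one step. The two faces of ylide 11 are equivalent, so the absolute configuration is decided by which face of the alkene reacts. An acyclic enol ester of a 2-oxobutanoate would therefore give racemic material. A chiral Lewis acid is not an option: oxirane 6 is an acid-labile, electron-rich oxirane that would undergo Meinwald rearrangement, and an enol oxygen chelates poorly. The two spectator oxygens of the butenoate are therefore tied into a cyclic acetal carrying a tert-butyl group, giving 10, in which the controlling stereocentre sits next to the double bond. The forward reaction must deliver the 2,5-cis relation (from the W-shaped ylide), the lactone carbonyl endo (so that the future C3 methyl is cis to the aryl groups) and attack anti to the tert-butyl group. Ylide 11 comes from 6 by cleavage of the oxirane C–C bond.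

**10 from 8 and 7, through 9.** The exocyclic alkene is the dehydrogenated form of 8, reached by bromination to 9 and loss of HBr. Dioxolanone 8 is the cis acetal of hydroxy acid 7, whose stereocentre is copied onto the acetal carbon before being destroyed. The (R)-acid is required so that the acetal carbon of 10 is R.

**6 from 4 and 1, through 5; 4 from 2 and 1, through 3.** The oxirane C–C bond and one C–O bond are cut to give aldehyde 1 and the benzylic ylide 5 of sulfonium salt 4. Both aryl halves thus come from the same aldehyde: 4 is made from 1 via alcohol 2 and bromide 3. The oxirane can be racemic, because both enantiomers open to the same achiral 11.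

## Alternatives that were turned down

**Alternative 1:** ketene–enol ether cyclobutanone with a temporary C2–C5 bond.
- **Disconnection:** O1 is removed and C2 joined directly to C5, giving cyclobutanone A1; this is cut at C3–C4 and C2–C5 into enol ether A2 and methylketene A3.
- **Forward key step:** [2+2] addition of A3 across A2. A Baeyer–Villiger oxidation then inserts O1 next to the benzylic carbon, and aryl-metal addition to the lactone and lactol reduction bring in the second aryl group.
- **For:** C3 arrives with both its methyl group and its oxygen, so no carboxyl-to-methyl sequence is needed. On this point it is stronger than the chosen route, which spends three steps there. All steps are ground-state reactions of known type.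
- **Against:** A3 is a monoalkylketene that dimerises readily and is far less electrophilic than halogenated ketenes, and A2 is a hindered trisubstituted enol ether. The C4 methyl must end up cis to the benzyloxy group and trans to the C3 methyl, a choice between two similar groups on a quaternary carbon for which the antarafacial ketene approach gives no clear bias. There is no handle for absolute configuration. C5 is set late by hydride delivery to an oxocarbenium ion under Lewis acid conditions that threaten the tertiary benzylic-type ether and C2–O1.
- **Comparison:** the symmetry of the target is not used, only three centres come from the key step, and the sequence is longer (about nine steps after A2 is made). The chosen strategy sets four centres and the absolute sense in one step.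

**Alternative 2:** Petasis–Ferrier rearrangement of an arylglycolate-derived enol acetal.
- **Disconnection:** the C3 methyl is removed to give ketone A4, which is cut at C4–C5 back to enol acetal A5 (from an arylglycolic acid, aldehyde 1 and ethylidenation of the lactone carbonyl).
- **Forward key step:** an aluminium Lewis acid ionises the acetal of A5 to an aryl oxocarbenium ion and an aluminium enolate, whose carbon closes onto the oxocarbenium carbon to give A4 with 2,5-cis and 4,5-trans relations.
- **For:** the rearrangement type is well established, and the absolute configuration comes from one isolable stereocentre rather than from face discrimination in a cycloaddition. On precedent and on certainty of the absolute sense it is stronger than the chosen route.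
- **Against:** the closure is formally 5-endo-trig, less favourable than in the six-membered series. The required enantiopure arylglycolic acid has to be made and resolved. The C3 carbinol remains to be built on a hindered ketone with two epimerisable α-centres, and a methyl nucleophile would enter anti to the C2 aryl group, giving the C3 epimer of the target. A methylenation, epoxidation and hydride detour would be needed, costing as many steps as the chosen end game.
- **Comparison:** similar or greater length, and the hardest centre is left to the end. The chosen strategy delivers the C3 oxygen with the correct orientation in the ring-forming step and takes both aryl groups from one aldehyde.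

**Alternative 3:** allylsilane–aldehyde annulation with silicon as masked hydroxyl.
- **Disconnection:** C3–OH is replaced by C3–Si (silane A6), which is cut at C4–C5 and O1–C2 into aldehyde 1 and allylsilane A7.
- **Forward key step:** the Lewis-acid-activated aldehyde 1 is attacked by the γ-carbon of A7 anti to silicon, silicon shifts from C2 to C3, and the alkoxide captures the benzylic cation at C2. Oxidation of C–Si with retention (Fleming–Tamao) then gives the alcohol.
- **For:** it is convergent, uses 1 directly, has the C3 methyl in place, and translates one stereocentre plus the (Z)-geometry of A7 into C2, C3 and C4. On paper it has the shortest end game, and here it is stronger than the chosen route.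
- **Against:** A7 is an enantiopure α-aryl-α-silyl allylsilane with a trisubstituted (Z)-alkene and needs a multistep asymmetric synthesis. The tertiary β-silyl cation can simply lose silicon (Sakurai allylation). The p-alkoxybenzyl cation at C2 is stable enough to lose stereochemical memory. Oxidation of a tertiary C–SiMe2Ph bond requires electrophilic removal of the phenyl group, conditions under which the electron-rich aryl rings and the benzylic ring ethers are attacked.
- **Comparison:** the risk is spread over three uncertain operations. The chosen route concentrates it in one step, and its dipolarophile comes in two steps from a chiral-pool acid.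

Key step: step 6

Remark: oxirane 6 is made and used as the racemate, because both enantiomers open to the same achiral ylide 11; all absolute stereochemistry comes from the acetal carbon of 10.

## Route

**Step 1**
Reactants: 1 4-(benzyloxy)-3-methoxybenzaldehyde (O-benzylvanillin)
Product: 2 [4-(benzyloxy)-3-methoxyphenyl]methanol
Conditions: NaBH4, MeOH, 0 °C
Reagents that add atoms: none
Why: Borohydride reduction of an aromatic aldehyde; the benzyl and methyl ethers are inert.

**Step 2**
Reactants: 2 [4-(benzyloxy)-3-methoxyphenyl]methanol
Product: 4 1-[4-(benzyloxy)-3-methoxybenzyl]thiolan-1-ium bromide, via benzyl bromide 3 (not isolated)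
Conditions: PBr3, CH2Cl2, 0 °C; then tetrahydrothiophene, acetone, 20 °C
Reagents that add atoms: phosphorus tribromide BrP(Br)Br; tetrahydrothiophene C1CCSC1
Why: PBr3 turns the electron-rich benzylic alcohol into bromide 3, which alkylates the sulfide at once (SN2); the salt should precipitate from acetone, so the labile bromide never has to be purified.

**Step 3**
Reactants: 4 1-[4-(benzyloxy)-3-methoxybenzyl]thiolan-1-ium bromide; 1 4-(benzyloxy)-3-methoxybenzaldehyde
Product: 6 trans-2,3-bis[4-(benzyloxy)-3-methoxyphenyl]oxirane (racemic), via sulfonium ylide 5 (not isolated)
Conditions: KOH (powder), MeCN, 0 → 20 °C; isolation on base-washed silica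
Reagents that add atoms: none
Why: Corey–Chaykovsky epoxidation: the semi-stabilised ylide 5 adds reversibly to the aldehyde and the anti betaine closes faster, so the trans-oxirane should predominate. Its configuration is not critical, because under electron-transfer conditions both stereoisomers are expected to open to the same ylide.

**Step 4**
Reactants: 7 (R)-2-hydroxybutanoic acid
Product: 8 (2R,5R)-2-tert-butyl-5-ethyl-1,3-dioxolan-4-one (cis)
Conditions: pivalaldehyde, TsOH·H2O (cat.), H2SO4 (cat.), pentane, reflux (Dean–Stark); cis isomer purified
Reagents that add atoms: pivalaldehyde CC(C)(C)C=O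
Why: Acid-catalysed acetalisation of an α-hydroxy acid with removal of water; the cis-dioxolanone is the favoured isomer, so the configuration of C5 is copied onto the new acetal carbon (self-regeneration of stereocentres). The trans isomer carries the opposite acetal configuration and must be removed.

**Step 5**
Reactants: 8 (2R,5R)-2-tert-butyl-5-ethyl-1,3-dioxolan-4-one
Product: 10 (2R,5Z)-2-tert-butyl-5-ethylidene-1,3-dioxolan-4-one, via bromo-dioxolanone 9 (not isolated)
Conditions: NBS, AIBN (cat.), PhCF3, 80 °C; then DBU, Et2O, 0 → 20 °C
Reagents that add atoms: none
Why: Wohl–Ziegler-type radical bromination at the captodative C5–H gives 9, and E2 loss of HBr towards the ethyl group gives the exocyclic alkene. The (Z)-isomer, with the methyl away from the lactone carbonyl, is expected to be favoured; the acetal carbon is untouched.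

**Step 6**
Reactants: 6 trans-2,3-bis[4-(benzyloxy)-3-methoxyphenyl]oxirane (racemic); 10 (2R,5Z)-2-tert-butyl-5-ethylidene-1,3-dioxolan-4-one
Product: 12 (2R,5S,6R,8R,9S)-6,8-bis[4-(benzyloxy)-3-methoxyphenyl]-2-tert-butyl-9-methyl-1,3,7-trioxaspiro[4.4]nonan-4-one, via carbonyl ylide 11 (not isolated)
Conditions: 10 (3 equiv), 9,10-dicyanoanthracene (10 mol%), biphenyl, MeCN, Ar, hν (420 nm), 20 °C
Reagents that add atoms: none
Why: Proposed new method: carbonyl ylides released from 2,3-diaryloxiranes by photoinduced electron transfer are known to add to acrylates, fumarates and maleic anhydride (the closest known reaction type) but not to a trisubstituted captodative alkene bearing a chiral acetal; here excited 9,10-dicyanoanthracene should oxidise the electron-rich oxirane 6, the radical cation breaks its C–C bond, back electron transfer gives the W-shaped ylide 11, and this electron-rich dipole adds to the lactone-activated alkene of 10 in a concerted suprafacial [4π+2π] cycloaddition. The oxolane ring is closed by forming C2–C3 and C4–C5 together in a six-electron cycloaddition, not a stepwise closure; the dioxolanone becomes the spiro ring without any of its bonds being made. C2 and C5 are set cis by the exo,exo geometry of 11. C3 and C4 keep the ring oxygen and the methyl group cis because the (Z)-alkene reacts suprafacially. Their relation to C2 and C5 needs the lactone carbonyl endo and the ring oxygen and (Z)-methyl exo, which is favoured by secondary overlap of the carbonyl with the ylide and because the other orientation would push the methyl group under an aryl ring. The absolute configuration comes from the acetal carbon: the tert-butyl group shields one face of the alkene, so 11, whose two faces are equivalent, should add to the Si face at C5 of (2R)-10. Because 11 is symmetrical there is no regiochemistry to control, and return of 11 to 6 only costs time; the minor adducts are diastereomers of 12 and are removed by chromatography or crystallisation.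

**Step 7**
Reactants: 12 (2R,5S,6R,8R,9S)-6,8-bis[4-(benzyloxy)-3-methoxyphenyl]-2-tert-butyl-9-methyl-1,3,7-trioxaspiro[4.4]nonan-4-one
Product: 13 (2R,3R,4S,5R)-2,5-bis[4-(benzyloxy)-3-methoxyphenyl]-3-(hydroxymethyl)-4-methyloxolan-3-ol
Conditions: LiAlH4, THF, 0 → 20 °C
Reagents that add atoms: none
Why: Hydride reduction of the lactone; the hemiacetal alkoxide collapses, freeing the C3 alkoxide, and the released pivalaldehyde is reduced as well. No bond to a ring stereocentre is broken (the C3 descriptor changes only by priority).

**Step 8**
Reactants: 13 (2R,3R,4S,5R)-2,5-bis[4-(benzyloxy)-3-methoxyphenyl]-3-(hydroxymethyl)-4-methyloxolan-3-ol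
Product: 14 [(2R,3R,4S,5R)-2,5-bis[4-(benzyloxy)-3-methoxyphenyl]-3-hydroxy-4-methyloxolan-3-yl]methyl 4-methylbenzenesulfonate
Conditions: TsCl, Et3N, Bu2SnO (cat.), CH2Cl2, 20 °C
Reagents that add atoms: 4-methylbenzenesulfonyl chloride Cc1ccc(S(=O)(=O)Cl)cc1
Why: Stannylene-acetal-catalysed monosulfonylation of a 1,2-diol: the tin acetal delivers the sulfonyl group to the primary oxygen, and the tertiary hydroxyl is not sulfonylated under these conditions.

**Step 9**
Reactants: 14 [(2R,3R,4S,5R)-2,5-bis[4-(benzyloxy)-3-methoxyphenyl]-3-hydroxy-4-methyloxolan-3-yl]methyl 4-methylbenzenesulfonate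
Product: 16 (2R,3S,4S,5R)-2,5-bis[4-(benzyloxy)-3-methoxyphenyl]-3,4-dimethyloxolan-3-ol, via spiro-oxirane 15 (not isolated)
Conditions: LiEt3BH (excess), THF, 0 → 20 °C
Reagents that add atoms: none
Why: The first equivalent of hydride deprotonates the tertiary hydroxyl, the alkoxide displaces the neighbouring sulfonate (3-exo-tet) to give 15, and LiEt3BH opens it by SN2 attack at the CH2 group. The C3–O bond is never broken, and direct hydride displacement of the sulfonate would give the same product.

**Step 10**
Reactants: 16 (2R,3S,4S,5R)-2,5-bis[4-(benzyloxy)-3-methoxyphenyl]-3,4-dimethyloxolan-3-ol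
Product: 17 (2R,3S,4S,5R)-2,5-bis(4-hydroxy-3-methoxyphenyl)-3,4-dimethyloxolan-3-ol
Conditions: H2 (1 atm), Pd/C, EtOAc, 20 °C
Reagents that add atoms: none
Why: Hydrogenolysis of aryl benzyl ethers on palladium; in a neutral aprotic solvent the phenol O–CH2Ph bonds should cleave much faster than the dialkyl benzylic bonds C2–O1 and C5–O1. The reaction is stopped after uptake of two equivalents of hydrogen.

## Compound list

1 | 4-(benzyloxy)-3-methoxybenzaldehyde | COc1cc(C=O)ccc1OCc1ccccc1 | starting material
2 | [4-(benzyloxy)-3-methoxyphenyl]methanol | COc1cc(CO)ccc1OCc1ccccc1 | intermediate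
3 | 1-(benzyloxy)-4-(bromomethyl)-2-methoxybenzene | COc1cc(CBr)ccc1OCc1ccccc1 | intermediate
4 | 1-[4-(benzyloxy)-3-methoxybenzyl]thiolan-1-ium bromide | COc1cc(C[S+]2CCCC2)ccc1OCc1ccccc1.[Br-] | intermediate
5 | [4-(benzyloxy)-3-methoxyphenyl](thiolan-1-ium-1-yl)methanide | COc1cc([CH-][S+]2CCCC2)ccc1OCc1ccccc1 | intermediate
6 | trans-2,3-bis[4-(benzyloxy)-3-methoxyphenyl]oxirane, racemic, (2S,3S) enantiomer drawn | COc1cc([C@@H]2O[C@H]2c2ccc(OCc3ccccc3)c(OC)c2)ccc1OCc1ccccc1 | intermediate
7 | (R)-2-hydroxybutanoic acid | CC[C@@H](O)C(=O)O | starting material
8 | (2R,5R)-2-tert-butyl-5-ethyl-1,3-dioxolan-4-one (cis) | CC[C@H]1O[C@@H](C(C)(C)C)OC1=O | intermediate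
9 | (2S)-5-bromo-2-tert-butyl-5-ethyl-1,3-dioxolan-4-one (acetal carbon unchanged in space, descriptor changed by priority; C5 not defined) | CCC1(Br)O[C@@H](C(C)(C)C)OC1=O | intermediate
10 | (2R,5Z)-2-tert-butyl-5-ethylidene-1,3-dioxolan-4-one | C/C=C1\O[C@@H](C(C)(C)C)OC1=O | intermediate
11 | 1,3-bis[4-(benzyloxy)-3-methoxyphenyl] carbonyl ylide, exo,exo (W-shaped) form, one resonance form drawn | COc1cc(/C=[O+]/[CH-]c2ccc(OCc3ccccc3)c(OC)c2)ccc1OCc1ccccc1 | intermediate
12 | (2R,5S,6R,8R,9S)-6,8-bis[4-(benzyloxy)-3-methoxyphenyl]-2-tert-butyl-9-methyl-1,3,7-trioxaspiro[4.4]nonan-4-one | COc1cc([C@H]2O[C@@H](c3ccc(OCc4ccccc4)c(OC)c3)[C@H](C)[C@@]25C(=O)O[C@H](C(C)(C)C)O5)ccc1OCc1ccccc1 | intermediate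
13 | (2R,3R,4S,5R)-2,5-bis[4-(benzyloxy)-3-methoxyphenyl]-3-(hydroxymethyl)-4-methyloxolan-3-ol | COc1cc([C@H]2O[C@@H](c3ccc(OCc4ccccc4)c(OC)c3)[C@H](C)[C@]2(CO)O)ccc1OCc1ccccc1 | intermediate
14 | [(2R,3R,4S,5R)-2,5-bis[4-(benzyloxy)-3-methoxyphenyl]-3-hydroxy-4-methyloxolan-3-yl]methyl 4-methylbenzenesulfonate | COc1cc([C@H]2O[C@@H](c3ccc(OCc4ccccc4)c(OC)c3)[C@H](C)[C@]2(COS(=O)(=O)c3ccc(C)cc3)O)ccc1OCc1ccccc1 | intermediate
15 | (3R,4R,6R,7S)-4,6-bis[4-(benzyloxy)-3-methoxyphenyl]-7-methyl-1,5-dioxaspiro[2.4]heptane | COc1cc([C@H]2O[C@@H](c3ccc(OCc4ccccc4)c(OC)c3)[C@H](C)[C@@]23CO3)ccc1OCc1ccccc1 | intermediate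
16 | (2R,3S,4S,5R)-2,5-bis[4-(benzyloxy)-3-methoxyphenyl]-3,4-dimethyloxolan-3-ol | COc1cc([C@H]2O[C@@H](c3ccc(OCc4ccccc4)c(OC)c3)[C@H](C)[C@]2(C)O)ccc1OCc1ccccc1 | intermediate
17 | (2R,3S,4S,5R)-2,5-bis(4-hydroxy-3-methoxyphenyl)-3,4-dimethyloxolan-3-ol | COc1cc([C@H]2O[C@@H](c3ccc(O)c(OC)c3)[C@H](C)[C@]2(C)O)ccc1O | target

## Step count and least certain steps

Total: 10 steps. Longest linear sequence: 8 steps (1, 2, 3, 6, 7, 8, 9, 10); the dipolarophile branch (4, 5) joins at step 6.

**Step 6 (key step, proposed new method).**
- Most likely failure: the hindered, donor-substituted alkene traps the ylide too slowly, so that reclosure, fragmentation of the ylide or secondary electron-transfer degradation of the electron-rich adduct takes over. Leakage to the exo orientation, or a stepwise radical-cation addition, would erode the C3/C4 relation to the aryl groups.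
- Fallback (known chemistry, from 6 back to 13): the C3 oxygen is no longer carried by the dipolarophile but introduced afterwards. The same photoinduced cycloaddition is run with (1R,2S,5R)-menthyl (E)-but-2-enoate F1, a plain β-substituted acrylate of the class for which the reaction is established. After separation of diastereomers this should give menthyl (2S,3R,4R,5R)-2,5-bis[4-(benzyloxy)-3-methoxyphenyl]-4-methyloxolane-3-carboxylate F2 (ester cis to the aryl groups, methyl trans). Deprotonation with LiN(iPr)2 at −78 °C and hydroxylation of the enolate with 2-(phenylsulfonyl)-3-phenyloxaziridine, on the face away from the C2 aryl group, should give menthyl (2R,3S,4S,5R)-2,5-bis[4-(benzyloxy)-3-methoxyphenyl]-3-hydroxy-4-methyloxolane-3-carboxylate F3. LiAlH4 then gives 13. Face control by the menthyl group is weak, so material is lost in the separation.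

**Step 5.**
- Most likely failure: radical bromination does not stop cleanly (allylic bromination after early loss of HBr, or hydrogen abstraction at the acetal C–H with ring opening), and the elimination may be incompletely (Z)-selective.
- Fallback (from 8 back to 10): an ionic route. The enolate of 8 (LiN(iPr)2, THF, −78 °C) is selenenylated with PhSeBr anti to the tert-butyl group to give (2S,5S)-2-tert-butyl-5-ethyl-5-(phenylselanyl)-1,3-dioxolan-4-one F4. Oxidation with H2O2 and syn-elimination of the selenoxide, which can only occur towards the ethyl group, gives 10.

**Step 3.**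
- Most likely failure: ionisation of the p-alkoxybenzyl–sulfur bond (the salt reverts or solvolyses before the ylide forms) and acid-induced rearrangement of the electron-rich oxirane during isolation.
- Fallback (from 1 back to 6, bypassing 2 to 5): McMurry coupling of 1 with low-valent titanium (TiCl4, Zn, THF, reflux) gives (E)-1,2-bis[4-(benzyloxy)-3-methoxyphenyl]ethene F5, which is epoxidised under neutral conditions with dimethyldioxirane in acetone at 0 °C.

**Step 8.**
- Most likely failure: slow sulfonylation of a neopentyl-type hydroxyl shielded by the cis aryl group at C2, with premature oxirane closure or a ring-expanding 1,2-shift of the benzylic C2 if forcing conditions are used.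
- Fallback (from 13 back to 15): Mitsunobu cyclodehydration (PPh3, diisopropyl azodicarboxylate, THF) activates the primary hydroxyl as an oxyphosphonium ion, which the tertiary hydroxyl displaces, giving 15 directly. Compound 15 is then isolated and opened with LiEt3BH as in step 9.

**Step 10.**
- Most likely failure: hydrogenolysis does not stop at the phenol ethers but goes on to the benzylic bonds C2–O1 and C5–O1, opening the ring.
- Fallback (from 16 back to 17): single-electron debenzylation in solution with lithium naphthalenide (LiC10H8), THF, −78 °C, titrated. The electron enters the unsubstituted phenyl ring of the benzyl group and expels an aryloxide, a far better leaving group than the ring alkoxide, and the resulting phenoxide rings resist further reduction.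

## Further compounds

F1 | step 6 | (1R,2S,5R)-menthyl (E)-but-2-enoate | C/C=C/C(=O)O[C@@H]1C[C@H](C)CC[C@H]1C(C)C
F2 | step 6 | (1R,2S,5R)-menthyl (2S,3R,4R,5R)-2,5-bis[4-(benzyloxy)-3-methoxyphenyl]-4-methyloxolane-3-carboxylate | COc1cc([C@H]2O[C@@H](c3ccc(OCc4ccccc4)c(OC)c3)[C@H](C)[C@H]2C(=O)O[C@@H]3C[C@H](C)CC[C@H]3C(C)C)ccc1OCc1ccccc1
F3 | step 6 | (1R,2S,5R)-menthyl (2R,3S,4S,5R)-2,5-bis[4-(benzyloxy)-3-methoxyphenyl]-3-hydroxy-4-methyloxolane-3-carboxylate | COc1cc([C@H]2O[C@@H](c3ccc(OCc4ccccc4)c(OC)c3)[C@H](C)[C@]2(C(=O)O[C@@H]3C[C@H](C)CC[C@H]3C(C)C)O)ccc1OCc1ccccc1
F4 | step 5 | (2S,5S)-2-tert-butyl-5-ethyl-5-(phenylselanyl)-1,3-dioxolan-4-one | CC[C@@]1([Se]c2ccccc2)O[C@@H](C(C)(C)C)OC1=O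
F5 | step 3 | (E)-1,2-bis[4-(benzyloxy)-3-methoxyphenyl]ethene | COc1cc(/C=C/c2ccc(OCc3ccccc3)c(OC)c2)ccc1OCc1ccccc1
F0 | step 8 | none | none
F0 | step 10 | none | none
A1 | alternative 1 | (2R,3S,4R)-3-(benzyloxy)-2-[4-(benzyloxy)-3-methoxyphenyl]-3,4-dimethylcyclobutan-1-one | O=C1[C@H](c2ccc(OCc3ccccc3)c(OC)c2)[C@@](C)(OCc2ccccc2)[C@H]1C
A2 | alternative 1 | 1-(benzyloxy)-4-[(1E)-2-(benzyloxy)prop-1-en-1-yl]-2-methoxybenzene | COc1cc(/C=C(\C)OCc2ccccc2)ccc1OCc1ccccc1
A3 | alternative 1 | methylketene | CC=C=O
A4 | alternative 2 | (2R,4S,5R)-2,5-bis[4-(benzyloxy)-3-methoxyphenyl]-4-methyloxolan-3-one | COc1cc([C@H]2O[C@@H](c3ccc(OCc4ccccc4)c(OC)c3)[C@H](C)C2=O)ccc1OCc1ccccc1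
A5 | alternative 2 | (2R,4Z,5R)-2,5-bis[4-(benzyloxy)-3-methoxyphenyl]-4-ethylidene-1,3-dioxolane | C/C=C1\O[C@H](c2ccc(OCc3ccccc3)c(OC)c2)O[C@@H]1c1ccc(OCc2ccccc2)c(OC)c1
A6 | alternative 3 | [(2R,3S,4S,5R)-2,5-bis[4-(benzyloxy)-3-methoxyphenyl]-3,4-dimethyloxolan-3-yl]dimethyl(phenyl)silane | COc1cc([C@H]2O[C@@H](c3ccc(OCc4ccccc4)c(OC)c3)[C@H](C)[C@]2(C)[Si](C)(C)c2ccccc2)ccc1OCc1ccccc1
A7 | alternative 3 | [(1R,2Z)-1-[4-(benzyloxy)-3-methoxyphenyl]-2-methylbut-2-en-1-yl]dimethyl(phenyl)silane | C/C=C(C)\[C@H](c1ccc(OCc2ccccc2)c(OC)c1)[Si](C)(C)c1ccccc1
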